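The runs come from a simulation with constants of no real substance.

**Late readings.** With time, Friday's flask nearly stops moving: starting material reads 52.9% at 1.33 h and 52.0% at 4.00 h. Saturday's and Monday's flasks share a partner charge, yet Monday's, with more second substrate, ends with more starting material, 22.0% against 9.0%.

the same everywhere: starting material 0.20 M; catalyst 0.20 mM

|  | partner | second substrate | remark | time |
|---|---|---|---|---|
| Saturday's | 0.24 M (fed, over 80 s) | 0.27 M | run made earlier |  |
| Monday's | 0.24 M (fed, over 80 s) | 0.60 M | run made earlier |  |
| Friday's | 0.12 M (fed, over 80 s) | 0.40 M | run made earlier |  |
| flask | 0.240 M (fed, over 80 s) | 0.400 M |  | 4.0 h |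

| run | time / h | starting material / % | target / % |
|---|---|---|---|
| Saturday's | 0.333 | 29.6 | 70.0 |
| Saturday's | 0.667 | 17.9 | 81.8 |
| Saturday's | 1.50 | 11.3 | 88.8 |
| Saturday's | 4.00 | 9.0 | 90.6 |
| Monday's | 0.333 | 35.0 | 64.9 |
| Monday's | 0.667 | 26.2 | 74.5 |
| Monday's | 1.50 | 21.6 | 77.8 |
| Monday's | 4.00 | 22.0 | 78.6 |
| Friday's | 0.500 | 55.1 | 44.2 |
| Friday's | 1.33 | 52.9 | 48.2 |
| Friday's | 2.50 | 52.4 | 47.3 |
| Friday's | 4.00 | 52.0 | 47.5 |

(standard deviation of a reading: 0.5 percentage points)

- the analysis behind the earlier runs scatters by 0.5 percentage points, standard deviation
- the reaction counts as stopped when no species that holds the starting material changes by six tenths of a point or more over the second half of the time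

- which holds at 4.0 h: what has brought the reaction to rest, or that it has not come to rest (it is still moving / all of the starting material has reacted / no working catalyst is left / forward and back rates have come level / the partner has run out first)
- how much of the starting material has reacted by 4.0 h
- how much target there is at 4.0 h, in percent of the starting material charged

**Shared partner.** Starting material and target sum to 99.6% in Saturday's last reading, so partner missing from the target is booked here to the second substrate. The feed of 80 s is far shorter than 4.0 h, so this reckoning ignores it. If each substrate reacts first order in itself, with partner and catalyst in common, dividing one rate by the other cancels time and partner. A constant remains. Last readings give 9.96 for Saturday's flask, 10.0 for Monday's and 10.6 for Friday's. Their mean, 10.2, is this reading of the selectivity factor: the log of the fall in c(starting material) over the log of the fall in c(second substrate).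

**Going round.** In the flask, the partner charge exceeds the starting material by 0.0400 M. Once the partner is used, the second substrate has taken that excess plus whatever starting material stays. Start from 15.5% left, midway between Saturday's and Monday's. The factor returns 13.7%; put back, that returns 15.3%. The rounds swing about the answer, so their mean, 14.5%, is this reckoning's figure, with 85.5% of the starting material reacted, the partner being the limiting reagent, its charge smaller than that of both substrates together.

**The forecast.** Its reading of the runs is that “the second substrate competes for the partner, which is then used up”. It says the partner has run out first, with 85% of the starting material reacted and 85% target, against 85.5% reacted in the reckoning above.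

**The result.** In the flask the partner has run out first: 0.0157% of the partner charge remains, 85.2% of the starting material has reacted, target stands at 85.2% of the starting material charged, and second product at 0.0696 M. With the other charges and the time held, partner charges of 0.220 M and 0.263 M are the nearest that shift the flask's conversion by 5 points.

    starting material + partner + catalyst → catalyst + target (k = 42.0 M⁻² s⁻¹)
    second substrate + partner + catalyst → catalyst + second product (k = 4.20 M⁻² s⁻¹)

**The neighbour.** A neighbour flask, otherwise like the flask, has 0.096 M of partner, less than its starting material. Its reckoning starts from the whole partner charge reacting with starting material, leaving 52.0% of that; the factor then gives 64.4%, and a second round 60.4%. That neighbour flask holds 61.5% starting material at 4.00 h.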